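**Retrosynthetic overview**

1. The target comes from the cis-2,6-disubstituted oxan-4-one by axial hydride delivery (sets C4).
2. The oxan-4-one comes from 3-(4-hydroxy-3,5-dimethoxyphenyl)cyclobutanone and 3-(4-hydroxy-3-methoxyphenyl)propanal by an acid-catalysed two-atom ring expansion: the aldehyde C=O inserts into the C2–C3 bond of the cyclobutanone (forms O1–C2 and C5–C6, sets C2 and C6).
3. The arylcyclobutanone comes from the C,O-dianion of 4-bromo-2,6-dimethoxyphenol and 3-ethoxycyclobutenone, then hydrogenation; the bromophenol comes from resorcinol (O-methylation, ortho-lithiation/oxidation, bromination).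
4. The aldehyde comes from a Heck coupling of 4-iodo-2-methoxyphenol with allyl alcohol; the iodophenol comes from anisole (ortho-lithiation/oxidation, iodination).
5. Ring order: both benzene rings and the four-membered ring are bought; the oxane ring is the only ring made, last, from the four-membered ring. No protecting groups are used.

Assumption: 3-ethoxycyclobut-2-en-1-one is taken as a catalogue compound, and the (S,S)-acid of step 9 is taken to give the (2S,6S) series; if the first run shows the opposite sense, the (R,R)-acid is used and nothing else changes.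

**Route**

Step 1
Reactants: 1 resorcinol (benzene-1,3-diol)
Product: 2 1,3-dimethoxybenzene
Conditions: MeI (2.5 equiv), K2CO3 (3 equiv), DMF, rt
Reagents that add atoms: iodomethane, CI
Why: Double Williamson O-methylation of the two phenols; no stereocentre is involved.

Step 2
Reactants: 2 1,3-dimethoxybenzene
Product: 5 2,6-dimethoxyphenol, via 2-lithio-1,3-dimethoxybenzene 3 (not isolated), via lithium (2,6-dimethoxyphenyl)trimethoxyborate 4 (not isolated)
Conditions: n-BuLi, THF, 0 °C → rt; B(OMe)3, −78 °C → rt; AcOH, 30% H2O2, 0 °C → rt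
Reagents that add atoms: hydrogen peroxide, OO
Why: Directed ortho-metalation at the C–H flanked by both methoxy groups, borylation, then peroxide oxidation of the aryl borate (aryl shift from boron to oxygen) gives the phenol.

Step 3
Reactants: 5 2,6-dimethoxyphenol
Product: 6 4-bromo-2,6-dimethoxyphenol
Conditions: NBS (1.0 equiv), CHCl3, −45 °C → rt
Reagents that add atoms: N-bromosuccinimide, O=C1CCC(=O)N1Br
Why: Electrophilic aromatic bromination; both positions ortho to the phenol are blocked, so the para position reacts.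

Step 4
Reactants: 6 4-bromo-2,6-dimethoxyphenol; 7 3-ethoxycyclobut-2-en-1-one
Product: 11 3-(4-hydroxy-3,5-dimethoxyphenyl)cyclobut-2-en-1-one, via lithium 4-bromo-2,6-dimethoxyphenolate 8 (not isolated), via lithium 4-lithio-2,6-dimethoxyphenolate 9 (not isolated), via dilithium cyclobutenolate adduct 10 (not isolated)
Conditions: n-BuLi (1.0 equiv), THF, −78 °C; t-BuLi (2.05 equiv), −78 °C; 7, −78 → 0 °C; 2 M HCl, 0 °C → rt
Reagents that add atoms: water, O
Why: O-deprotonation and bromine–lithium exchange give the C,O-dianion, which adds 1,2 to the vinylogous ester; aqueous acid then ionises the tertiary allylic alcohol and hydrolyses the enol ether with carbonyl transposition (Stork–Danheiser sequence).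

Step 5
Reactants: 11 3-(4-hydroxy-3,5-dimethoxyphenyl)cyclobut-2-en-1-one
Product: 12 3-(4-hydroxy-3,5-dimethoxyphenyl)cyclobutan-1-one
Conditions: H2 (1 atm), 5% Pd/C, EtOAc, rt
Reagents that add atoms: none
Why: Chemoselective catalytic hydrogenation of the conjugated C=C; the product is achiral (mirror plane through C1 and C3).

Step 6
Reactants: 13 anisole (methoxybenzene)
Product: 16 2-methoxyphenol, via 2-lithioanisole 14 (not isolated), via lithium (2-methoxyphenyl)trimethoxyborate 15 (not isolated)
Conditions: n-BuLi, TMEDA, Et2O, 0 °C → rt; B(OMe)3, −78 °C → rt; AcOH, 30% H2O2, 0 °C → rt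
Reagents that add atoms: hydrogen peroxide, OO
Why: Directed ortho-metalation of anisole, borylation and peroxide oxidation of the aryl borate place the hydroxyl next to the methoxy group.

Step 7
Reactants: 16 2-methoxyphenol
Product: 17 4-iodo-2-methoxyphenol
Conditions: NaI, NaOH, aq. NaOCl, MeOH, 0 °C
Reagents that add atoms: sodium iodide, [Na+].[I-]
Why: Electrophilic aromatic iodination by hypoiodite made in situ; the phenoxide is the stronger director and sends iodine para to oxygen.

Step 8
Reactants: 17 4-iodo-2-methoxyphenol; 18 prop-2-en-1-ol (allyl alcohol)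
Product: 19 3-(4-hydroxy-3-methoxyphenyl)propanal
Conditions: Pd(OAc)2 (3 mol %), Bu4NCl, NaHCO3, DMF, 45 °C
Reagents that add atoms: none
Why: Heck reaction under ligand-free phase-transfer (Jeffery) conditions; the arylpalladium adds to the terminal carbon and β-hydride elimination toward the carbinol gives the enol, hence the saturated aldehyde.

Step 9
Reactants: 12 3-(4-hydroxy-3,5-dimethoxyphenyl)cyclobutan-1-one; 19 3-(4-hydroxy-3-methoxyphenyl)propanal
Product: 21 (2S,6S)-2-(4-hydroxy-3,5-dimethoxyphenyl)-6-[2-(4-hydroxy-3-methoxyphenyl)ethyl]oxan-4-one, via quinone methide enol 20 (not isolated)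
Conditions: 19 (1.5 equiv), (S,S)-IDPi Brønsted acid HN[P(=NSO2CF3)(O2R)]2, O2R = (S)-3,3'-bis(4-tert-butylphenyl)-1,1'-binaphthalene-2,2'-diolate (5 mol %), CHCl3/toluene 1:1, −40 → −20 °C
Reagents that add atoms: none
Why: Proposed new method: the confined strong acid protonates the cyclobutanone oxygen and the strained C2–C3 bond breaks with push from the para-hydroxyl (donor–acceptor cyclobutane logic, about 26 kcal/mol of strain released) to give quinone methide enol 20 held by the chiral anion; the aldehyde oxygen adds reversibly to the quinone-methide carbon to give an O-benzylic oxocarbenium ion, and the enol closes onto it (C5–C6 bond) through a chair transition state with both substituents equatorial inside the catalyst pocket, which fixes C6 as S and, because the benzylic C2–O bond stays reversible, C2 as its 2,6-cis (S) partner; this stepwise ionic ring expansion (four to six members) is closest to the BF3·OEt2-promoted formal [4+2] reaction of 3-alkoxycyclobutanones with aldehydes, the Sc(OTf)3-catalysed [4+2] annulation of aryl donor–acceptor cyclobutane diesters with aldehydes and the IDPi-catalysed asymmetric Prins cyclisation, and has not been shown for a 3-arylcyclobutanone or in enantioselective form.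

Step 10
Reactants: 21 (2S,6S)-2-(4-hydroxy-3,5-dimethoxyphenyl)-6-[2-(4-hydroxy-3-methoxyphenyl)ethyl]oxan-4-one
Product: 22 (2S,4R,6S)-2-(4-hydroxy-3,5-dimethoxyphenyl)-6-[2-(4-hydroxy-3-methoxyphenyl)ethyl]oxan-4-ol (CNP0302691.1)
Conditions: NaBH4, MeOH, −20 °C
Reagents that add atoms: none
Why: Borohydride reduction of the ketone; the chair has the C2 aryl and C6 side chain equatorial and the small hydride attacks axially, giving the equatorial (4R) alcohol cis to both substituents, while C2 and C6 are untouched.

**Compound list**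

1 | resorcinol | Oc1cccc(O)c1 | starting material
2 | 1,3-dimethoxybenzene | COc1cccc(OC)c1 | intermediate
3 | 2-lithio-1,3-dimethoxybenzene | COc1cccc(OC)c1[Li] | intermediate (not isolated)
4 | lithium (2,6-dimethoxyphenyl)trimethoxyborate | [Li+].COc1cccc(OC)c1[B-](OC)(OC)OC | intermediate (not isolated)
5 | 2,6-dimethoxyphenol | COc1cccc(OC)c1O | intermediate
6 | 4-bromo-2,6-dimethoxyphenol | COc1cc(Br)cc(OC)c1O | intermediate
7 | 3-ethoxycyclobut-2-en-1-one | CCOC1=CC(=O)C1 | starting material
8 | lithium 4-bromo-2,6-dimethoxyphenolate | [Li+].COc1cc(Br)cc(OC)c1[O-] | intermediate (not isolated)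
9 | lithium 4-lithio-2,6-dimethoxyphenolate | [Li+].COc1cc([Li])cc(OC)c1[O-] | intermediate (not isolated)
10 | dilithium 3-ethoxy-1-(3,5-dimethoxy-4-oxidophenyl)cyclobut-2-en-1-olate | [Li+].[Li+].CCOC1=CC([O-])(C1)c1cc(OC)c([O-])c(OC)c1 | intermediate (not isolated)
11 | 3-(4-hydroxy-3,5-dimethoxyphenyl)cyclobut-2-en-1-one | COc1cc(cc(OC)c1O)C1=CC(=O)C1 | intermediate
12 | 3-(4-hydroxy-3,5-dimethoxyphenyl)cyclobutan-1-one | COc1cc(cc(OC)c1O)C1CC(=O)C1 | intermediate
13 | anisole | COc1ccccc1 | starting material
14 | 2-lithioanisole | COc1ccccc1[Li] | intermediate (not isolated)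
15 | lithium (2-methoxyphenyl)trimethoxyborate | [Li+].COc1ccccc1[B-](OC)(OC)OC | intermediate (not isolated)
16 | 2-methoxyphenol | COc1ccccc1O | intermediate
17 | 4-iodo-2-methoxyphenol | COc1cc(I)ccc1O | intermediate
18 | prop-2-en-1-ol | C=CCO | starting material
19 | 3-(4-hydroxy-3-methoxyphenyl)propanal | COc1cc(CCC=O)ccc1O | intermediate
20 | 4-(3-hydroxybut-3-en-1-ylidene)-2,6-dimethoxycyclohexa-2,5-dien-1-one | COC1=CC(=CCC(O)=C)C=C(OC)C1=O | intermediate (not isolated)
21 | (2S,6S)-2-(4-hydroxy-3,5-dimethoxyphenyl)-6-[2-(4-hydroxy-3-methoxyphenyl)ethyl]oxan-4-one | COc1cc(CC[C@H]2CC(=O)C[C@@H](c3cc(OC)c(O)c(OC)c3)O2)ccc1O | intermediate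
22 | (2S,4R,6S)-2-(4-hydroxy-3,5-dimethoxyphenyl)-6-[2-(4-hydroxy-3-methoxyphenyl)ethyl]oxan-4-ol | COc1cc(CC[C@H]2C[C@@H](O)C[C@@H](c3cc(OC)c(O)c(OC)c3)O2)ccc1O | target

**Step count**

Total: 10 steps (5 to cyclobutanone 12, 3 to aldehyde 19, 2 after the union).
Longest linear sequence: 7 steps (steps 1–5, 9, 10).

**Three steps most likely to fail**

Step 9 (the proposed new ring expansion). The ring-opened intermediate may simply lose a proton to give the (E)-4-arylbut-3-en-2-one. Aldehyde 19 may self-condense or cyclise onto its own electron-rich ring. The level of enantiocontrol is unknown. The fallback is known chemistry without ring expansion; it sets out from aldehyde 19 and phenol 5 and comes back at target 22. Phenol 5 is formylated para by the Duff reaction (hexamethylenetetramine, TFA, reflux; aq. HCl) to 4-hydroxy-3,5-dimethoxybenzaldehyde F1, which is acetylated (Ac2O, pyridine) to 4-formyl-2,6-dimethoxyphenyl acetate F2. Aldehyde 19 is allylated with allylboronic acid pinacol ester under catalysis by (R)-3,3'-bis(2,4,6-triisopropylphenyl)-1,1'-binaphthyl-2,2'-diyl hydrogen phosphate (toluene, −30 °C; the catalyst enantiomer that gives the (S)-alcohol is used) to give, through the pinacol boronate 2-{[(3S)-1-(4-hydroxy-3-methoxyphenyl)hex-5-en-3-yl]oxy}-4,4,5,5-tetramethyl-1,3,2-dioxaborolane F3, the alcohol (S)-1-(4-hydroxy-3-methoxyphenyl)hex-5-en-3-ol F4. Prins cyclisation of F4 and F2 (TFA, CH2Cl2, 0 °C → rt) gives the all-cis ester (2S,4R,6S)-2-(4-acetoxy-3,5-dimethoxyphenyl)-6-[2-(4-hydroxy-3-methoxyphenyl)ethyl]oxan-4-yl trifluoroacetate F5, and K2CO3 in MeOH removes both esters to give 22.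

Step 4 (dianion addition to the vinylogous ester). Bromine–lithium exchange on the electron-rich phenolate may be incomplete, the dianion may be poorly soluble, and the hydroxyaryl cyclobutenone may not survive the acidic work-up. The fallback builds the four-membered ring by a [2+2] cycloaddition; it sets out from 6 and comes back at 12. Phenol 6 is acetylated (Ac2O, pyridine) to 4-bromo-2,6-dimethoxyphenyl acetate F6, and Stille coupling with tributyl(vinyl)stannane (Pd(PPh3)4, toluene, 100 °C) gives 4-ethenyl-2,6-dimethoxyphenyl acetate F7. Dichloroketene made in situ (Cl3CCOCl, Zn–Cu couple, POCl3, Et2O, rt) adds to F7 to give racemic 4-(2,2-dichloro-3-oxocyclobutyl)-2,6-dimethoxyphenyl acetate F8. Zn in AcOH (50 °C) removes both chlorines to give 2,6-dimethoxy-4-(3-oxocyclobutyl)phenyl acetate F9, and K2CO3 in MeOH frees the phenol to give 12.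

Step 8 (Heck coupling of the free iodophenol with allyl alcohol). The electron-rich free phenol may slow the catalyst, the branched regioisomer may form, and the aldehyde may self-condense in the basic medium. The fallback joins the three-carbon unit by a B-alkyl Suzuki–Miyaura coupling; it sets out from 17 and comes back at 19. 3,3-Dimethoxyprop-1-ene is hydroborated with 9-BBN-H (THF, rt) to 9-(3,3-dimethoxypropyl)-9-borabicyclo[3.3.1]nonane F10. Coupling of F10 with 17 (PdCl2(dppf), aq. K3PO4, THF/DMF, 60 °C) gives 4-(3,3-dimethoxypropyl)-2-methoxyphenol F11, and 1 M HCl in THF (rt) hydrolyses the acetal to give 19.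

**Further compounds**

F1 | step 9 | 4-hydroxy-3,5-dimethoxybenzaldehyde | COc1cc(C=O)cc(OC)c1O
F2 | step 9 | 4-formyl-2,6-dimethoxyphenyl acetate | COc1cc(C=O)cc(OC)c1OC(C)=O
F3 | step 9 | 2-{[(3S)-1-(4-hydroxy-3-methoxyphenyl)hex-5-en-3-yl]oxy}-4,4,5,5-tetramethyl-1,3,2-dioxaborolane | COc1cc(CC[C@H](OB2OC(C)(C)C(C)(C)O2)CC=C)ccc1O
F4 | step 9 | (S)-1-(4-hydroxy-3-methoxyphenyl)hex-5-en-3-ol | COc1cc(CC[C@H](O)CC=C)ccc1O
F5 | step 9 | (2S,4R,6S)-2-(4-acetoxy-3,5-dimethoxyphenyl)-6-[2-(4-hydroxy-3-methoxyphenyl)ethyl]oxan-4-yl trifluoroacetate | COc1cc(CC[C@H]2C[C@@H](OC(=O)C(F)(F)F)C[C@@H](c3cc(OC)c(OC(C)=O)c(OC)c3)O2)ccc1O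
F6 | step 4 | 4-bromo-2,6-dimethoxyphenyl acetate | COc1cc(Br)cc(OC)c1OC(C)=O
F7 | step 4 | 4-ethenyl-2,6-dimethoxyphenyl acetate | COc1cc(C=C)cc(OC)c1OC(C)=O
F8 | step 4 | racemic 4-(2,2-dichloro-3-oxocyclobutyl)-2,6-dimethoxyphenyl acetate | COc1cc(cc(OC)c1OC(C)=O)C1CC(=O)C1(Cl)Cl
F9 | step 4 | 2,6-dimethoxy-4-(3-oxocyclobutyl)phenyl acetate | COc1cc(cc(OC)c1OC(C)=O)C1CC(=O)C1
F10 | step 8 | 9-(3,3-dimethoxypropyl)-9-borabicyclo[3.3.1]nonane | COC(CCB1C2CCCC1CCC2)OC
F11 | step 8 | 4-(3,3-dimethoxypropyl)-2-methoxyphenol | COc1cc(CCC(OC)OC)ccc1O
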